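**Assumption (remark on the chemistry):** the sense of induction of the chiral phosphoric acid at C4 cannot be predicted with certainty; the (R) acid is written, and its enantiomer would be taken if the first experiment shows the opposite sense. Flavan numbering (O1, C2 to C8a) and ring letters A, C, B (upper unit) and D, F, E (lower unit) are used throughout.

## Retrosynthetic overview

1. The target is robinetinidol-(4α→6)-epigallocatechin. It is traced back to its deca-O-benzyl ether, and the C3–OH and C2–H of ring C to hydroboration of a 4-aryl-flav-2-ene, in which C4 alone dictates C2 and C3.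
2. Key disconnection: three components are joined around ring C in one operation. These are a 2-arylbenzofuran (rings A and B with O1, C2, C4), the carbon of dibromocarbene (becomes C3), and a C8-blocked perbenzyl epigallocatechin (rings D, F, E; new bond C4–C6 of ring D).
3. Ring order: rings A, B and D/F/E are bought. The furan ring (O1, C2, C4, C4a, C8a) is closed by an intramolecular Wittig reaction and then enlarged by one carbon to the pyran ring C.
4. Enabling feature: in ring C, O1 and the ring-B aryl on C2 flank the C2–C3–C4 unit, so at the flavylium oxidation level this unit is the allyl-cation part of an aromatic 1-benzopyrylium. A halocyclopropane across C2–C4 of the benzofuran therefore opens to it, and its C4 terminus is the atom that must bond to ring D.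

Key step: step 7

## Route

Step 1
Reactants: 1 4-(benzyloxy)-2-hydroxybenzaldehyde
Product: 2 5-(benzyloxy)-2-(hydroxymethyl)phenol
Conditions: NaBH4, MeOH, 0 °C
Reagents that add atoms: none
Why: Hydride reduction of the aldehyde to the benzylic alcohol, chemoselective beside the phenol and the benzyl ether; no stereocentre is formed.

Step 2
Reactants: 2 5-(benzyloxy)-2-(hydroxymethyl)phenol
Product: 3 [4-(benzyloxy)-2-hydroxybenzyl]triphenylphosphonium bromide
Conditions: PPh3·HBr, MeCN, reflux
Reagents that add atoms: triphenylphosphine hydrobromide, [Br-].c1ccc(cc1)[PH+](c1ccccc1)c1ccccc1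
Why: The benzylic alcohol, activated by the ortho-hydroxy and para-benzyloxy groups, ionises under HBr and is captured by PPh3 (benzylic substitution to a phosphonium salt); no stereocentre is formed.

Step 3
Reactants: 3 [4-(benzyloxy)-2-hydroxybenzyl]triphenylphosphonium bromide; 4 3,4,5-tris(benzyloxy)benzoyl chloride
Product: 6 6-(benzyloxy)-2-[3,4,5-tris(benzyloxy)phenyl]-1-benzofuran, via O-aroyl phosphonium salt 5 (not isolated)
Conditions: Et3N, toluene, reflux
Reagents that add atoms: none
Why: O-Acylation of the phenol gives 5, whose ylide attacks the neighbouring ester carbonyl in an intramolecular Wittig reaction that closes the furan ring and expels Ph3P=O; no stereocentre is formed.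

Step 4
Reactants: 7 (−)-epigallocatechin, (2R,3R)
Product: 8 (2R,3R)-5,7-bis(benzyloxy)-2-[3,4,5-tris(benzyloxy)phenyl]chroman-3-ol
Conditions: BnBr, K2CO3, DMF, −20 °C → rt, argon
Reagents that add atoms: benzyl bromide, BrCc1ccccc1
Why: Williamson etherification of the five phenols, which K2CO3 deprotonates while the C3 alcohol stays free; low temperature and exclusion of air should suppress C2 epimerisation and pyrogallol oxidation, so both stereocentres are kept.

Step 5
Reactants: 8 (2R,3R)-5,7-bis(benzyloxy)-2-[3,4,5-tris(benzyloxy)phenyl]chroman-3-ol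
Product: 9 (2R,3R)-3,5,7-tris(benzyloxy)-2-[3,4,5-tris(benzyloxy)phenyl]chromane
Conditions: NaH, BnBr, Bu4NI (cat.), THF–DMF, 0 °C → rt
Reagents that add atoms: benzyl bromide, BrCc1ccccc1
Why: Williamson etherification of the secondary alkoxide; with all phenols capped no quinone methide can form, so C2 and C3 are not touched.

Step 6
Reactants: 9 (2R,3R)-3,5,7-tris(benzyloxy)-2-[3,4,5-tris(benzyloxy)phenyl]chromane
Product: 10 (2R,3R)-3,5,7-tris(benzyloxy)-8-bromo-2-[3,4,5-tris(benzyloxy)phenyl]chromane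
Conditions: NBS, CH2Cl2, −78 → 0 °C
Reagents that add atoms: N-bromosuccinimide, BrN1C(=O)CCC1=O
Why: Electrophilic aromatic bromination; the phloroglucinol-type ring D is the most electron-rich ring and C8 its more reactive position in 5,7-di-O-alkyl flavan ethers, so one equivalent of NBS should cap C8 and leave C6 as the only nucleophilic CH.

Step 7
Reactants: 6 6-(benzyloxy)-2-[3,4,5-tris(benzyloxy)phenyl]-1-benzofuran; 10 (2R,3R)-3,5,7-tris(benzyloxy)-8-bromo-2-[3,4,5-tris(benzyloxy)phenyl]chromane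
Product: 14 (4S)-7-(benzyloxy)-3-bromo-4-{(2R,3R)-3,5,7-tris(benzyloxy)-8-bromo-2-[3,4,5-tris(benzyloxy)phenyl]chroman-6-yl}-2-[3,4,5-tris(benzyloxy)phenyl]-4H-chromene, via dibromocyclopropane 11 (not isolated), via tert-butyl ketal 12 (not isolated), via flavylium phosphate ion pair 13 (not isolated)
Conditions: CHBr3, KOt-Bu (excess), hexane–THF, −20 → 0 °C; filter, exchange solvent; then 10, (R)-3,3'-bis(2,4,6-triisopropylphenyl)-1,1'-binaphthyl-2,2'-diyl hydrogen phosphate (10 mol %), 4 Å MS, toluene, −30 → 0 °C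
Reagents that add atoms: bromoform, BrC(Br)Br
Why: Proposed new method: dibromocarbene adds in a [2+1] cycloaddition to the enol-ether bond of the furan ring of 6 (attack at the future C4, charge at C2 held by O1 and ring B) to give 11, whose endo C–Br bond ionises with disrotatory opening of the shared C2–C4 bond, so that the five-membered ring (O1, C2, C4, C4a, C8a) takes up the carbene carbon as C3 and becomes the six-membered aromatic 1-benzopyrylium ring C, held as ketal 12 until the acid releases it as ion pair 13. Ring D of 10 then attacks C4 of 13 in a Friedel–Crafts reaction and the phosphate removes the proton, which regenerates the acid. The closest known reaction types are the Ciamician–Dennstedt-type ring expansion of benzofurans by dihalocarbenes to 3-halo-1-benzopyrylium species, the condensation of flavylium salts with phloroglucinol ethers at C4, and the chiral-phosphate ion pairing of benzopyrylium ions released from chromene ketals; new are their telescoping and the use of the phosphate to set C4 with an ether-protected flavan as the nucleophile. Ring C is not closed by a cyclisation: it arises only by this one-carbon enlargement, the transient cyclopropane closing by cheletropic addition and opening electrocyclically. The one new stereocentre, C4, should be set as (S) by the chiral phosphate, which covers one face of the planar cation while ring D approaches the other; the catalyst enantiomer has to be matched to 10. Needed are C4 over C2 attack, secured by the quaternary aryl-bearing C2 and the bulk of 10, C6 over C8 attack in ring D, secured by the bromine at C8, and carbene addition at the furan bond only, the sole non-benzenoid electron-rich C=C in 6.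

Step 8
Reactants: 14 (4S)-7-(benzyloxy)-3-bromo-4-{(2R,3R)-3,5,7-tris(benzyloxy)-8-bromo-2-[3,4,5-tris(benzyloxy)phenyl]chroman-6-yl}-2-[3,4,5-tris(benzyloxy)phenyl]-4H-chromene
Product: 15 (4S)-7-(benzyloxy)-4-{(2R,3R)-3,5,7-tris(benzyloxy)-2-[3,4,5-tris(benzyloxy)phenyl]chroman-6-yl}-2-[3,4,5-tris(benzyloxy)phenyl]-4H-chromene
Conditions: Bu3SnH (excess), azobisisobutyronitrile (cat.), toluene, 90 °C
Reagents that add atoms: none
Why: Radical-chain hydrodehalogenation: the tin radical abstracts bromine from the vinylic C3 and the aryl C8 (the C8 cap has done its work), and the sp2 radicals take hydrogen from Bu3SnH faster than they can rearrange; the C4–H bond is not involved, so C4 keeps its configuration.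

Step 9
Reactants: 15 (4S)-7-(benzyloxy)-4-{(2R,3R)-3,5,7-tris(benzyloxy)-2-[3,4,5-tris(benzyloxy)phenyl]chroman-6-yl}-2-[3,4,5-tris(benzyloxy)phenyl]-4H-chromene
Product: 17 (2R,3S,4S)-7-(benzyloxy)-4-{(2R,3R)-3,5,7-tris(benzyloxy)-2-[3,4,5-tris(benzyloxy)phenyl]chroman-6-yl}-2-[3,4,5-tris(benzyloxy)phenyl]chroman-3-ol, via C3 alkylborane 16 (not isolated)
Conditions: BH3·SMe2, THF, 0 °C → rt; then NaOH, H2O2, H2O, 0 °C
Reagents that add atoms: hydrogen peroxide, OO
Why: Hydroboration–oxidation of the C2=C3 enol ether (known for flav-2-enes): boron goes to C3 (β to O1, away from the aryl-bearing C2) and hydrogen to C2 in a syn addition on the face opposite the pseudo-axial ring D at C4, and oxidation with retention should give the 2,3-trans-3,4-trans arrangement, so C2 (R) and C3 (S) are both controlled by C4.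

Step 10
Reactants: 17 (2R,3S,4S)-7-(benzyloxy)-4-{(2R,3R)-3,5,7-tris(benzyloxy)-2-[3,4,5-tris(benzyloxy)phenyl]chroman-6-yl}-2-[3,4,5-tris(benzyloxy)phenyl]chroman-3-ol
Product: 18 robinetinidol-(4α→6)-epigallocatechin, (2R,3S,4S)-4-[(2R,3R)-3,5,7-trihydroxy-2-(3,4,5-trihydroxyphenyl)chroman-6-yl]-2-(3,4,5-trihydroxyphenyl)chromane-3,7-diol
Conditions: H2 (1 atm), Pd(OH)2/C, THF–MeOH–H2O, rt
Reagents that add atoms: none
Why: Hydrogenolysis of the ten benzyl ethers under neutral conditions, a standard last step for benzylated flavan dimers; the interflavan C4–C6 bond and all five stereocentres should not be affected.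

## Compound list

1 | 4-(benzyloxy)-2-hydroxybenzaldehyde | O=Cc1ccc(OCc2ccccc2)cc1O | starting material
2 | 5-(benzyloxy)-2-(hydroxymethyl)phenol | OCc1ccc(OCc2ccccc2)cc1O | intermediate
3 | [4-(benzyloxy)-2-hydroxybenzyl]triphenylphosphonium bromide | [Br-].Oc1cc(OCc2ccccc2)ccc1C[P+](c1ccccc1)(c1ccccc1)c1ccccc1 | intermediate
4 | 3,4,5-tris(benzyloxy)benzoyl chloride | O=C(Cl)c1cc(OCc2ccccc2)c(OCc2ccccc2)c(OCc2ccccc2)c1 | starting material
5 | {4-(benzyloxy)-2-[3,4,5-tris(benzyloxy)benzoyloxy]benzyl}triphenylphosphonium bromide (not isolated) | [Br-].O=C(Oc1cc(OCc2ccccc2)ccc1C[P+](c1ccccc1)(c1ccccc1)c1ccccc1)c1cc(OCc2ccccc2)c(OCc2ccccc2)c(OCc2ccccc2)c1 | intermediate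
6 | 6-(benzyloxy)-2-[3,4,5-tris(benzyloxy)phenyl]-1-benzofuran | c1ccccc1COc1ccc2cc(-c3cc(OCc4ccccc4)c(OCc4ccccc4)c(OCc4ccccc4)c3)oc2c1 | intermediate
7 | (−)-epigallocatechin, (2R,3R) | c1c(O)cc2c(c1O)C[C@@H](O)[C@@H](c1cc(O)c(O)c(O)c1)O2 | starting material
8 | (2R,3R)-5,7-bis(benzyloxy)-2-[3,4,5-tris(benzyloxy)phenyl]chroman-3-ol | c1c(OCc3ccccc3)cc2c(c1OCc1ccccc1)C[C@@H](O)[C@@H](c1cc(OCc3ccccc3)c(OCc3ccccc3)c(OCc3ccccc3)c1)O2 | intermediate
9 | (2R,3R)-3,5,7-tris(benzyloxy)-2-[3,4,5-tris(benzyloxy)phenyl]chromane | c1c(OCc3ccccc3)cc2c(c1OCc1ccccc1)C[C@@H](OCc1ccccc1)[C@@H](c1cc(OCc3ccccc3)c(OCc3ccccc3)c(OCc3ccccc3)c1)O2 | intermediate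
10 | (2R,3R)-3,5,7-tris(benzyloxy)-8-bromo-2-[3,4,5-tris(benzyloxy)phenyl]chromane | c1c(OCc3ccccc3)c(Br)c2c(c1OCc1ccccc1)C[C@@H](OCc1ccccc1)[C@@H](c1cc(OCc3ccccc3)c(OCc3ccccc3)c(OCc3ccccc3)c1)O2 | intermediate
11 | rac-4-(benzyloxy)-1,1-dibromo-1a-[3,4,5-tris(benzyloxy)phenyl]-1a,6b-dihydro-1H-cyclopropa[b][1]benzofuran (cis-fused, racemic, not isolated) | c1ccccc1COc1ccc2c(c1)OC1(c3cc(OCc4ccccc4)c(OCc4ccccc4)c(OCc4ccccc4)c3)C2C1(Br)Br | intermediate
12 | rac-7-(benzyloxy)-3-bromo-2-tert-butoxy-2-[3,4,5-tris(benzyloxy)phenyl]-2H-chromene (not isolated) | c1ccccc1COc1ccc2C=C(Br)C(OC(C)(C)C)(c3cc(OCc4ccccc4)c(OCc4ccccc4)c(OCc4ccccc4)c3)Oc2c1 | intermediate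
13 | 7-(benzyloxy)-3-bromo-2-[3,4,5-tris(benzyloxy)phenyl]chromenylium (R)-3,3'-bis(2,4,6-triisopropylphenyl)-1,1'-binaphthyl-2,2'-diyl phosphate (ion pair, not isolated; the axial (R) configuration is not expressed in the SMILES) | c1ccccc1COc1ccc2cc(Br)c(-c3cc(OCc4ccccc4)c(OCc4ccccc4)c(OCc4ccccc4)c3)[o+]c2c1.[O-]P1(=O)Oc2c(-c4c(C(C)C)cc(C(C)C)cc4C(C)C)cc3ccccc3c2-c2c(O1)c(-c4c(C(C)C)cc(C(C)C)cc4C(C)C)cc1ccccc21 | intermediate
14 | (4S)-7-(benzyloxy)-3-bromo-4-{(2R,3R)-3,5,7-tris(benzyloxy)-8-bromo-2-[3,4,5-tris(benzyloxy)phenyl]chroman-6-yl}-2-[3,4,5-tris(benzyloxy)phenyl]-4H-chromene | c1ccccc1COc1ccc2c(c1)OC(c1cc(OCc3ccccc3)c(OCc3ccccc3)c(OCc3ccccc3)c1)=C(Br)[C@@H]2c1c(OCc3ccccc3)c(Br)c2c(c1OCc1ccccc1)C[C@@H](OCc1ccccc1)[C@@H](c1cc(OCc3ccccc3)c(OCc3ccccc3)c(OCc3ccccc3)c1)O2 | intermediate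
15 | (4S)-7-(benzyloxy)-4-{(2R,3R)-3,5,7-tris(benzyloxy)-2-[3,4,5-tris(benzyloxy)phenyl]chroman-6-yl}-2-[3,4,5-tris(benzyloxy)phenyl]-4H-chromene | c1ccccc1COc1ccc2c(c1)OC(c1cc(OCc3ccccc3)c(OCc3ccccc3)c(OCc3ccccc3)c1)=C[C@@H]2c1c(OCc3ccccc3)cc2c(c1OCc1ccccc1)C[C@@H](OCc1ccccc1)[C@@H](c1cc(OCc3ccccc3)c(OCc3ccccc3)c(OCc3ccccc3)c1)O2 | intermediate
16 | C3 alkylborane of 15: BH2 on C3 and H on C2, both on the face opposite ring D; 2-aryl, 3-boryl and 4-aryl all trans (not isolated) | c1ccccc1COc1ccc2c(c1)O[C@H](c1cc(OCc3ccccc3)c(OCc3ccccc3)c(OCc3ccccc3)c1)[C@@H](B)[C@@H]2c1c(OCc3ccccc3)cc2c(c1OCc1ccccc1)C[C@@H](OCc1ccccc1)[C@@H](c1cc(OCc3ccccc3)c(OCc3ccccc3)c(OCc3ccccc3)c1)O2 | intermediate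
17 | (2R,3S,4S)-7-(benzyloxy)-4-{(2R,3R)-3,5,7-tris(benzyloxy)-2-[3,4,5-tris(benzyloxy)phenyl]chroman-6-yl}-2-[3,4,5-tris(benzyloxy)phenyl]chroman-3-ol | c1ccccc1COc1ccc2c(c1)O[C@H](c1cc(OCc3ccccc3)c(OCc3ccccc3)c(OCc3ccccc3)c1)[C@@H](O)[C@@H]2c1c(OCc3ccccc3)cc2c(c1OCc1ccccc1)C[C@@H](OCc1ccccc1)[C@@H](c1cc(OCc3ccccc3)c(OCc3ccccc3)c(OCc3ccccc3)c1)O2 | intermediate
18 | robinetinidol-(4α→6)-epigallocatechin, (2R,3S,4S)-4-[(2R,3R)-3,5,7-trihydroxy-2-(3,4,5-trihydroxyphenyl)chroman-6-yl]-2-(3,4,5-trihydroxyphenyl)chromane-3,7-diol | Oc1ccc2c(c1)O[C@H](c1cc(O)c(O)c(O)c1)[C@@H](O)[C@@H]2c1c(O)cc2c(c1O)C[C@@H](O)[C@@H](c1cc(O)c(O)c(O)c1)O2 | target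

## Step count and risks

Total step count: 10. Longest linear sequence: 7 steps (steps 1, 2, 3, 7, 8, 9, 10; the branch through steps 4 to 6 is equally long).

**Step 7 (bears the label).** The chiral phosphate may discriminate the two faces of the planar cation poorly, or the crude ketal may ionise sluggishly in the presence of residual salts. The fallback uses known chemistry only and keeps the ring enlargement. It sets out from 6 and 10. The dibromocarbene ring expansion of 6 is run as above, and the crude ketal 12 is treated with HBF4·OEt2 in Et2O to precipitate 7-(benzyloxy)-3-bromo-2-[3,4,5-tris(benzyloxy)phenyl]chromenylium tetrafluoroborate F1. This salt is condensed with 10 in CH2Cl2–MeCN with 2,6-di-tert-butylpyridine as proton acceptor (uncatalysed condensation of a flavylium salt with a phloroglucinol ether). No facial preference is expected, so 14 should form together with its (4R) epimer F2. The two diastereomers are separated by chromatography, and F2 may be returned to F1 and 10 by HBF4 (acid reversal of the C4 arylation) for another pass. The route is rejoined at 14.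

**Step 9.** The borane may fail to reach the shielded, trisubstituted enol ether, or the β-alkoxyborane may eliminate and open ring C. The fallback sets out from 15. Dihydroxylation (OsO4 cat., N-methylmorpholine N-oxide, acetone–THF–H2O) on the face opposite ring D should give the cis-2,3-diol hemiketal F3. Ionic deoxygenation of its anomeric C2–OH (Et3SiH, BF3·OEt2, CH2Cl2–MeCN, −40 °C) then proceeds through the C2 oxocarbenium ion. Hydride is expected to enter cis to the C3 oxygen, as in the reduction of aryl C-glycoside hemiketals, to give the all-equatorial 2,3-trans product. The route is rejoined at 17.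

**Step 8.** The shielded vinylic bromide may be reduced incompletely, or the vinyl and aryl radicals may transfer hydrogen from the benzylic ether positions and give by-products. The fallback sets out from 14 and replaces the radical chain by a two-electron hydrodebromination: Pd(OAc)2, 2-dicyclohexylphosphino-2',6'-dimethoxybiphenyl, HCO2Na, DMF, 80 °C (oxidative addition at both C–Br bonds, hydride from formate, reductive elimination). It passes through no new compound (F0) and rejoins the route at 15; any material that keeps the aryl bromide would still converge on 18 in step 10.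

## Further compounds

F1 | step 7 | 7-(benzyloxy)-3-bromo-2-[3,4,5-tris(benzyloxy)phenyl]chromenylium tetrafluoroborate | c1ccccc1COc1ccc2cc(Br)c(-c3cc(OCc4ccccc4)c(OCc4ccccc4)c(OCc4ccccc4)c3)[o+]c2c1.F[B-](F)(F)F
F2 | step 7 | (4R)-7-(benzyloxy)-3-bromo-4-{(2R,3R)-3,5,7-tris(benzyloxy)-8-bromo-2-[3,4,5-tris(benzyloxy)phenyl]chroman-6-yl}-2-[3,4,5-tris(benzyloxy)phenyl]-4H-chromene (C4 epimer of 14) | c1ccccc1COc1ccc2c(c1)OC(c1cc(OCc3ccccc3)c(OCc3ccccc3)c(OCc3ccccc3)c1)=C(Br)[C@H]2c1c(OCc3ccccc3)c(Br)c2c(c1OCc1ccccc1)C[C@@H](OCc1ccccc1)[C@@H](c1cc(OCc3ccccc3)c(OCc3ccccc3)c(OCc3ccccc3)c1)O2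
F0 | step 8 | none | none
F3 | step 9 | (2R,3S,4S)-7-(benzyloxy)-4-{(2R,3R)-3,5,7-tris(benzyloxy)-2-[3,4,5-tris(benzyloxy)phenyl]chroman-6-yl}-2-[3,4,5-tris(benzyloxy)phenyl]chromane-2,3-diol (2-OH and 3-OH cis, both trans to ring D) | c1ccccc1COc1ccc2c(c1)O[C@](O)(c1cc(OCc3ccccc3)c(OCc3ccccc3)c(OCc3ccccc3)c1)[C@@H](O)[C@@H]2c1c(OCc3ccccc3)cc2c(c1OCc1ccccc1)C[C@@H](OCc1ccccc1)[C@@H](c1cc(OCc3ccccc3)c(OCc3ccccc3)c(OCc3ccccc3)c1)O2
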